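Quinone numbering used here: C1 = carbonyl flanked by both substituents, C2 = heptadecyl carbon, C3 = CH, C4 = the other carbonyl, C5 = CH, C6 = methoxy carbon.
Retrosynthesis: the C1 oxygen is removed first (C1–H of 3-heptadecyl-5-methoxyphenol, oxidised last); then ring bonds C1–C2 and C5–C6 are cut together, leaving a four-carbon piece C2–C3–C4(O)–C5 and a two-carbon piece C6(OMe)–C1.
Enabling feature: C2–C5, with oxygen on C4 and the chain on C2, is the C6–C5–C4–C3 diene of a 6-alkyl-4-oxy-2H-pyran-2-one ring whose O1–C2 lactone bridge can leave as CO2; C6(OMe)–C1 is the C=C of 1,1-dimethoxyethene, whose second methoxy group is the leaving group for aromatisation.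
Forward: the chain is joined first (C16 bromide onto the 6-methyl group of 4-hydroxy-6-methyl-2H-pyran-2-one) and the 4-OH becomes a triflate (diene activator and masked phenol). The benzene ring then arises in one operation by [4+2] cycloaddition, CO2 extrusion and loss of methanol; triflate cleavage and para-oxidation give the quinone.
Stereochemistry: the target has no stereocentre; the two bridgehead centres of the racemic cycloadduct are transient.

Key step: step 3

Remark: 1,1-dimethoxyethene (ketene dimethyl acetal) is taken as a purchasable reagent; otherwise it comes in one step from bromoacetaldehyde dimethyl acetal and KOt-Bu.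

Step 1
Reactants: 1 4-hydroxy-6-methyl-2H-pyran-2-one; 2 1-bromohexadecane
Product: 4 6-heptadecyl-4-hydroxy-2H-pyran-2-one, via dilithiated pyranone dianion 3 (not isolated)
Conditions: LiN(i-Pr)2 (2.3 equiv), THF/DMPU, −78 °C; then 2, −78 → 0 °C; aq. HCl work-up
Reagents that add atoms: none
Why: Lateral dianion alkylation: after the 4-OH, the vinylogous 6-methyl group is deprotonated to 3, whose carbanion carbon is the more nucleophilic site, so SN2 attack on the primary bromide should lengthen the methyl group to heptadecyl without O-alkylation.

Step 2
Reactants: 4 6-heptadecyl-4-hydroxy-2H-pyran-2-one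
Product: 5 6-heptadecyl-2-oxo-2H-pyran-4-yl trifluoromethanesulfonate
Conditions: Tf2O (1.1 equiv), 2,6-lutidine (1.3 equiv), CH2Cl2, −78 → 0 °C
Reagents that add atoms: trifluoromethanesulfonic anhydride, O=S(=O)(OS(=O)(=O)C(F)(F)F)C(F)(F)F
Why: O-Sulfonylation of the vinylogous acid at O-4 (enol triflate formation) should give 5, in which the triflyloxy group both lowers the LUMO of the pyranone diene and masks the later phenol oxygen.

Step 3
Reactants: 5 6-heptadecyl-2-oxo-2H-pyran-4-yl trifluoromethanesulfonate; 6 1,1-dimethoxyethene
Product: 9 3-heptadecyl-5-methoxyphenyl trifluoromethanesulfonate, via bridged lactone cycloadduct 7 (not isolated), via dimethoxycyclohexadiene ketal 8 (not isolated)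
Conditions: 6 (5 equiv), 2,6-di-tert-butyl-4-methylpyridine (0.2 equiv), 4 Å molecular sieves, toluene, sealed tube, 110 °C; then pyridinium p-toluenesulfonate (0.5 equiv), 25 °C
Reagents that add atoms: none
Why: Proposed new method: the lactone dienoate of 5 (C3–C6 of the pyranone ring, LUMO lowered by the ring carbonyl and by the inductively withdrawing 4-triflyloxy group) should take up the electron-rich C=C of 6 in an asynchronous inverse-electron-demand [4+2] cycloaddition in which the nucleophilic CH2 of 6 bonds to C6 and the acetal carbon to C3, giving bridged lactone 7, which loses CO2 by retro-[4+2] to ketal 8 and then methanol (acid-assisted) to arene 9. The closest known reaction type is the inverse-electron-demand Diels–Alder reaction of 2-pyranones bearing a 3-ester group with 1,1-dimethoxyethene, which gives methyl aryl ethers with the same regiochemistry; it has not been shown for a 2-pyranone activated only by a 4-sulfonyloxy group, hence the label. The carbocycle is closed by an intermolecular suprafacial [4πs+2πs] cycloaddition that forms both new ring bonds (C6–CH2 leading, C3–C(OMe)2 following), and the oxygen-containing bridge of 7 is a temporary ring excised as CO2. The two bridgehead stereocentres of racemic 7 are destroyed on CO2 loss, so no stereocentre needs control. The step needs regioselectivity (CH2 to C6 and not to C3) and chemoselectivity (cycloaddition instead of addition–elimination at C4 with loss of triflate): the first is secured by the polarisation of the dienoate, whose δ-carbon C6 is the electrophilic terminus and whose α-carbon C3 is the enolate-like terminus that closes onto the developing dimethoxycarbenium centre, the second by the buffered, non-polar medium that favours the concerted path, and the direction of the final elimination is fixed because only the former CH2 carries hydrogen next to the ketal carbon.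

Step 4
Reactants: 9 3-heptadecyl-5-methoxyphenyl trifluoromethanesulfonate
Product: 10 3-heptadecyl-5-methoxyphenol
Conditions: Et4NOH (aq., 2.5 equiv), 1,4-dioxane, 25 °C; then 1 M HCl
Reagents that add atoms: none
Why: Sulfonate ester hydrolysis: hydroxide attacks sulfur of the aryl triflate and S–O cleavage should release the phenolate (phenol 10 after acidification), the methyl ether and the chain being inert.

Step 5
Reactants: 10 3-heptadecyl-5-methoxyphenol
Product: 11 2-heptadecyl-6-methoxycyclohexa-2,5-diene-1,4-dione (2-heptadecyl-6-methoxy-1,4-benzoquinone)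
Conditions: (KSO3)2NO (2.5 equiv), KH2PO4, Bu4NHSO4 (cat.), CH2Cl2/H2O, 25 °C
Reagents that add atoms: dipotassium nitrosodisulfonate, [K+].[K+].[O]N(S(=O)(=O)[O-])S(=O)(=O)[O-]
Why: Teuber oxidation: one nitroxyl radical removes the phenolic hydrogen and a second adds through its oxygen at the free para carbon (between the methoxy and heptadecyl carbons), so that loss of imidodisulfonate should give the para-quinone with oxygen at exactly the carbon the cycloaddition left as C–H.

Compound list
1 | 4-hydroxy-6-methyl-2H-pyran-2-one | CC1=CC(O)=CC(=O)O1 | starting material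
2 | 1-bromohexadecane | CCCCCCCCCCCCCCCCBr | starting material
3 | dilithium dianion of 1 (4-oxido-6-lithiomethyl-2H-pyran-2-one) | [Li+].[Li+].[CH2-]C1=CC([O-])=CC(=O)O1 | intermediate
4 | 6-heptadecyl-4-hydroxy-2H-pyran-2-one | CCCCCCCCCCCCCCCCCC1=CC(O)=CC(=O)O1 | intermediate
5 | 6-heptadecyl-2-oxo-2H-pyran-4-yl trifluoromethanesulfonate | CCCCCCCCCCCCCCCCCC1=CC(OS(=O)(=O)C(F)(F)F)=CC(=O)O1 | intermediate
6 | 1,1-dimethoxyethene | C=C(OC)OC | starting material
7 | racemic 1-heptadecyl-8,8-dimethoxy-3-oxo-2-oxabicyclo[2.2.2]oct-5-en-5-yl trifluoromethanesulfonate (one enantiomer drawn; the bridge fixes the relative configuration) | CCCCCCCCCCCCCCCCC[C@]12CC(OC)(OC)[C@H](C(=O)O1)C(OS(=O)(=O)C(F)(F)F)=C2 | intermediate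
8 | 5-heptadecyl-3,3-dimethoxycyclohexa-1,5-dien-1-yl trifluoromethanesulfonate | CCCCCCCCCCCCCCCCCC1=CC(OS(=O)(=O)C(F)(F)F)=CC(OC)(OC)C1 | intermediate
9 | 3-heptadecyl-5-methoxyphenyl trifluoromethanesulfonate | CCCCCCCCCCCCCCCCCc1cc(OC)cc(OS(=O)(=O)C(F)(F)F)c1 | intermediate
10 | 3-heptadecyl-5-methoxyphenol | CCCCCCCCCCCCCCCCCc1cc(O)cc(OC)c1 | intermediate
11 | 2-heptadecyl-6-methoxycyclohexa-2,5-diene-1,4-dione | CCCCCCCCCCCCCCCCCC1=CC(=O)C=C(OC)C1=O | target

Total step count: 5. Longest linear sequence: 5 steps (1 → 4 → 5 → 9 → 10 → 11).

Steps most likely to fail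

1. Step 3 (bears the label). Risk: the cycloaddition may be too slow for a diene without an acyl activator, so that oligomerisation of the ketene acetal or ionic addition–elimination at C4 (displacement of triflate) overtakes ring formation. Fallback with known chemistry, setting out from 2 and coming back at 10 (steps 1–4 are then bypassed): 2 is turned with Mg in THF into hexadecylmagnesium bromide F1, which is cross-coupled with commercial 3,5-dimethoxybenzyl bromide under Li2CuCl4 catalysis (THF, −10 → 25 °C) to 1-heptadecyl-3,5-dimethoxybenzene F2. Cleavage of one of the two equivalent methyl ethers with NaSEt in DMF at 140 °C should then give 10, and step 5 follows unchanged.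

2. Step 1. Risk: sluggish SN2 reaction of the long-chain bromide with the aggregated dianion, leading to incomplete conversion, proton transfer or competing O-alkylation. Fallback, setting out from 1 (through its dianion 3) and coming back at 4: carbonyl addition replaces substitution. Dianion 3 is added to commercial hexadecanal to give racemic 4-hydroxy-6-(2-hydroxyheptadecyl)-2H-pyran-2-one F3, which is dehydrated (TsOH, toluene, reflux, water separator) to 6-[(E)-heptadec-1-en-1-yl]-4-hydroxy-2H-pyran-2-one F4. Hydrogenation of the side-chain double bond (H2, 1 atm, Pd/C, EtOAc, 25 °C, stopped after one equivalent) should then give 4.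

3. Step 5. Risk: over-oxidation or attack at an ortho position by the nitroxyl radical, and poor contact between the aqueous oxidant and the lipophilic phenol. Fallback, setting out from 10 and coming back at 11: two-electron oxidation with PhI(OAc)2 (2.2 equiv) in MeOH at 0 °C should methoxylate the para carbon twice to the quinone monoketal 3-heptadecyl-4,4,5-trimethoxycyclohexa-2,5-dien-1-one F5. Ketal hydrolysis (aq. HCl, acetone, 25 °C) should then give 11.

Further compounds
F1 | step 3 | hexadecylmagnesium bromide | CCCCCCCCCCCCCCCC[Mg]Br
F2 | step 3 | 1-heptadecyl-3,5-dimethoxybenzene | CCCCCCCCCCCCCCCCCc1cc(OC)cc(OC)c1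
F3 | step 1 | 4-hydroxy-6-(2-hydroxyheptadecyl)-2H-pyran-2-one (racemic) | CCCCCCCCCCCCCCCC(O)CC1=CC(O)=CC(=O)O1
F4 | step 1 | 6-[(E)-heptadec-1-en-1-yl]-4-hydroxy-2H-pyran-2-one | CCCCCCCCCCCCCCC/C=C/C1=CC(O)=CC(=O)O1
F5 | step 5 | 3-heptadecyl-4,4,5-trimethoxycyclohexa-2,5-dien-1-one | CCCCCCCCCCCCCCCCCC1=CC(=O)C=C(OC)C1(OC)OC
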